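The route rests on disconnecting the C4a=C5 alkene of the isochromene-6,8-dione core: ring B is a 4-ylidene-4H-pyran, so C4a is the masked carbonyl carbon of a 4-pyranone, and the C6 ketone with its C5 methyl is the matching nucleophile. One operation, a silyl-triflate-driven condensation of that methyl ketone onto the pyranone carbonyl, forms C4a=C5 and closes ring A without touching the preset quaternary centre C7. The precursor is a kojic-acid-derived 4-pyranone that carries the (E)-tert-butyl acrylate at C3 and, at C8a, a 2-methyl-3-oxo-2-(triethylsilyloxy)butanoyl group whose C7 comes from (S)-lactic acid. The orsellinate is attached last.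

Key step: step 12

Remark: isochromene numbering is used (ring A = C4a, C5, C6, C7, C8, C8a; ring B = C1, O2, C3, C4, C4a, C8a). The target is (7R), which corresponds to replacing the α-hydrogen of (S)-lactic acid with retention. The carbinol carbon made in step 2 is carried as an epimer mixture because it becomes the C6 ketone. The C7 oxygen is silylated before C6 is oxidised, so no open-chain intermediate has a free tertiary ketol between two ketones.

Step 1
Reactants: 1 (S)-lactic acid; 2 pivalaldehyde
Product: 3 (2S,5S)-2-tert-butyl-5-methyl-1,3-dioxolan-4-one (cis)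
Conditions: p-TsOH·H2O (cat.), H2SO4 (cat.), pentane, reflux, Dean–Stark; recrystallisation (pentane/Et2O, −78 °C)
Reagents that add atoms: none
Why: Acid-catalysed acetalisation with azeotropic removal of water (Seebach dioxolanone formation) sets the acetal centre C2 under thermodynamic control, and crystallisation should deliver the cis isomer with tert-butyl and methyl on the same face.

Step 2
Reactants: 3 (2S,5S)-2-tert-butyl-5-methyl-1,3-dioxolan-4-one
Product: 5 (2S,5R)-2-tert-butyl-5-(1-hydroxyethyl)-5-methyl-1,3-dioxolan-4-one (carbinol epimers), via lithium enolate 4 (not isolated)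
Conditions: LiN(iPr)2, THF, −78 °C; MeCHO, −78 °C; aq. NH4Cl
Reagents that add atoms: acetaldehyde, CC=O
Why: Aldol addition under Seebach's self-regeneration of stereocentres: the tert-butyl group at C2 shields one face of the planar enolate, so acetaldehyde should enter anti to it, in the place of the former C–H, fixing the future C7 with overall retention (the carbinol centre is uncontrolled and is later oxidised).

Step 3
Reactants: 5 (2S,5R)-2-tert-butyl-5-(1-hydroxyethyl)-5-methyl-1,3-dioxolan-4-one
Product: 6 (2R)-2,3-dihydroxy-2-methylbutanoic acid (C3 epimers)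
Conditions: 2 M aq. HCl/THF, 60 °C; evaporation, azeotropic drying (toluene)
Reagents that add atoms: water, O
Why: Acid hydrolysis of the acylal releases volatile pivalaldehyde without breaking any bond at the quaternary centre, and acid instead of base avoids retro-aldol cleavage of the β-hydroxy acid derivative.

Step 4
Reactants: 6 (2R)-2,3-dihydroxy-2-methylbutanoic acid
Product: 7 triethylsilyl (2R)-2-methyl-2,3-bis(triethylsilyloxy)butanoate
Conditions: Et3SiOTf (3.5 equiv), 2,6-lutidine, CH2Cl2, 0 °C → rt; pentane, filtration (non-aqueous work-up)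
Reagents that add atoms: triethylsilyl trifluoromethanesulfonate, CC[Si](CC)(CC)OS(=O)(=O)C(F)(F)F
Why: Exhaustive O-silylation with a silyl triflate and a hindered pyridine base, the standard way to silylate tertiary alcohols, caps both hydroxyls and the acid in one operation.

Step 5
Reactants: 7 triethylsilyl (2R)-2-methyl-2,3-bis(triethylsilyloxy)butanoate
Product: 8 (2R)-2-methyl-2,3-bis(triethylsilyloxy)butanoyl chloride
Conditions: (COCl)2 (1.2 equiv), DMF (cat.), CH2Cl2, 0 °C → rt; evaporation, used crude
Reagents that add atoms: oxalyl chloride, ClC(=O)C(=O)Cl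
Why: Vilsmeier-type conversion of a silyl ester into the acid chloride liberates Et3SiCl instead of HCl, so the two silyl ethers should survive these neutral conditions.

Step 6
Reactants: 9 kojic acid
Product: 10 6-(hydroxymethyl)-4-oxo-4H-pyran-3-yl trifluoromethanesulfonate
Conditions: PhNTf2 (1.05 equiv), Et3N, DMF, 0 °C → rt
Reagents that add atoms: N-phenylbis(trifluoromethanesulfonimide), O=S(=O)(N(c1ccccc1)S(=O)(=O)C(F)(F)F)C(F)(F)F
Why: Chemoselective O-triflation: Et3N deprotonates only the acidic enolic 5-OH, and PhNTf2 transfers triflyl to such phenoxide-type oxygens while leaving the primary alcohol alone.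

Step 7
Reactants: 10 6-(hydroxymethyl)-4-oxo-4H-pyran-3-yl trifluoromethanesulfonate
Product: 12 tert-butyl (E)-3-[4-oxo-5-(trifluoromethylsulfonyloxy)-4H-pyran-2-yl]acrylate, via pyranone aldehyde 11 (not isolated)
Conditions: activated MnO2 (10 equiv), Ph3P=CHCO2tBu (1.3 equiv), CH2Cl2, rt
Reagents that add atoms: (tert-butoxycarbonylmethylene)triphenylphosphorane, CC(C)(C)OC(=O)C=P(c1ccccc1)(c1ccccc1)c1ccccc1
Why: Tandem oxidation–Wittig olefination: MnO2 oxidises the allylic-type hydroxymethyl group and the stabilised ylide traps the electrophilic aldehyde in situ, which should give the (E)-enoate.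

Step 8
Reactants: 12 tert-butyl (E)-3-[4-oxo-5-(trifluoromethylsulfonyloxy)-4H-pyran-2-yl]acrylate
Product: 13 tert-butyl (E)-3-[4-oxo-5-(trimethylstannyl)-4H-pyran-2-yl]acrylate
Conditions: Me3SnSnMe3 (1.5 equiv), Pd(PPh3)4 (5 mol %), LiCl (3 equiv), 1,4-dioxane, 90 °C
Reagents that add atoms: hexamethylditin, C[Sn](C)(C)[Sn](C)(C)C
Why: Palladium-catalysed stannylation of an enol triflate with a ditin: the electron-poor C–OTf bond adds to zerovalent palladium, chloride exchange and transmetalation with the Sn–Sn reagent follow, and reductive elimination gives the stannane.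

Step 9
Reactants: 13 tert-butyl (E)-3-[4-oxo-5-(trimethylstannyl)-4H-pyran-2-yl]acrylate; 8 (2R)-2-methyl-2,3-bis(triethylsilyloxy)butanoyl chloride
Product: 14 tert-butyl (E)-3-{5-[(2R)-2-methyl-2,3-bis(triethylsilyloxy)butanoyl]-4-oxo-4H-pyran-2-yl}acrylate
Conditions: Pd2(dba)3 (2.5 mol %), P(2-furyl)3 (10 mol %), CuI (10 mol %), toluene, 60 °C
Reagents that add atoms: none
Why: Stille acylation (Milstein–Stille ketone synthesis): the acid chloride adds to zerovalent palladium, the sp2 carbon of the stannane transfers in preference to methyl, and reductive elimination forms the C8–C8a ketone, while the acid chloride has no α-hydrogen and so can neither form a ketene nor epimerise.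

Step 10
Reactants: 14 tert-butyl (E)-3-{5-[(2R)-2-methyl-2,3-bis(triethylsilyloxy)butanoyl]-4-oxo-4H-pyran-2-yl}acrylate
Product: 15 tert-butyl (E)-3-{5-[(2R)-3-hydroxy-2-methyl-2-(triethylsilyloxy)butanoyl]-4-oxo-4H-pyran-2-yl}acrylate (carbinol epimers)
Conditions: AcOH/THF/H2O (3:1:1), rt
Reagents that add atoms: none
Why: Selective acid-catalysed solvolysis of silyl ethers: the secondary triethylsilyl ether should cleave far faster than the tertiary one at C7, which is more hindered and deactivated by the adjacent C8 ketone.

Step 11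
Reactants: 15 tert-butyl (E)-3-{5-[(2R)-3-hydroxy-2-methyl-2-(triethylsilyloxy)butanoyl]-4-oxo-4H-pyran-2-yl}acrylate
Product: 16 tert-butyl (E)-3-{5-[(2R)-2-methyl-3-oxo-2-(triethylsilyloxy)butanoyl]-4-oxo-4H-pyran-2-yl}acrylate
Conditions: Dess–Martin periodinane, CH2Cl2, 0 °C → rt
Reagents that add atoms: none
Why: Dess–Martin oxidation of the secondary alcohol under near-neutral conditions gives the C6 methyl ketone, and C7, which bears no hydrogen and a silylated oxygen, can neither epimerise nor undergo a ketol shift.

Step 12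
Reactants: 16 tert-butyl (E)-3-{5-[(2R)-2-methyl-3-oxo-2-(triethylsilyloxy)butanoyl]-4-oxo-4H-pyran-2-yl}acrylate
Product: 19 tert-butyl (E)-3-[(7R)-7-methyl-6,8-dioxo-7-(triethylsilyloxy)-7,8-dihydro-6H-isochromen-3-yl]acrylate, via trimethylsilyl enol ether 17 (not isolated), via C4a-silyloxy adduct 18 (not isolated)
Conditions: Me3SiOTf (3 equiv), iPr2NEt (4 equiv), CH2Cl2, −78 → 0 °C
Reagents that add atoms: none
Why: Proposed new method: Me3SiOTf with iPr2NEt should turn the only enolisable position of 16, the C5 methyl of the C6 ketone, into enol silane 17 and should also silylate the basic pyranone oxygen to a 4-silyloxypyrylium ion, whereupon C5 adds to the oxygen-bearing carbon C4a to give adduct 18, a further equivalent of silyl triflate removes the C4a oxygen as hexamethyldisiloxane, and the base takes a proton from C5 to leave the C4a=C5 bond. The closest known reaction types are the Mukaiyama-type addition of enol silanes to 4-pyranones and chromones activated by silyl triflates (which normally occurs at the carbon next to the ring oxygen) and the Knoevenagel-type condensation of C–H acids at C4 of O-acylated or O-alkylated 4-pyranones to give 4-ylidene-4H-pyrans; a plain methyl ketone attacking the silyloxy-bearing carbon intramolecularly has not been shown. Ring A closes in a 6-(enolexo)-exo-trig aldol mode with respect to the C4a–O bond of the activated carbonyl. No stereocentre is formed, and C7, being quaternary and O-silylated, can neither epimerise nor undergo a ketol shift. The selectivity needed is attack at C4a and not at C1, which is likewise ortho to C8a, would also give a six-membered ring and is therefore not excluded by the tether; it should be secured by the rotamer about C8a–C8 in which the C8 carbonyl points away from the C4a oxygen (placing the C7 arm beside C4a) and by the fact that only the C4a adduct has a leaving group and collapses irreversibly to the neutral vinylogous ester, whereas a C1 adduct can revert to the aromatic pyrylium ion. Keeping the mixture at or below 0 °C should spare the tert-butyl ester and the C7 triethylsilyl ether.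

Step 13
Reactants: 20 orsellinic acid
Product: 21 triethylsilyl 2-methyl-4,6-bis(triethylsilyloxy)benzoate
Conditions: Et3SiOTf (3.5 equiv), 2,6-lutidine, CH2Cl2, 0 °C → rt; pentane, filtration (non-aqueous work-up)
Reagents that add atoms: triethylsilyl trifluoromethanesulfonate, CC[Si](CC)(CC)OS(=O)(=O)C(F)(F)F
Why: Exhaustive silylation with silyl triflate and hindered base covers both phenols (including the hydrogen-bonded ortho one) and the acid at a temperature well below that at which the β-resorcylic acid decarboxylates.

Step 14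
Reactants: 21 triethylsilyl 2-methyl-4,6-bis(triethylsilyloxy)benzoate
Product: 22 2-methyl-4,6-bis(triethylsilyloxy)benzoyl chloride
Conditions: (COCl)2 (1.2 equiv), DMF (cat.), CH2Cl2, 0 °C → rt; evaporation, used crude
Reagents that add atoms: oxalyl chloride, ClC(=O)C(=O)Cl
Why: The same neutral silyl-ester-to-acid-chloride conversion as in step 5 (Vilsmeier activation) applies, and aryl silyl ethers are inert to it.

Step 15
Reactants: 19 tert-butyl (E)-3-[(7R)-7-methyl-6,8-dioxo-7-(triethylsilyloxy)-7,8-dihydro-6H-isochromen-3-yl]acrylate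
Product: 23 tert-butyl (E)-3-[(7R)-7-hydroxy-7-methyl-6,8-dioxo-7,8-dihydro-6H-isochromen-3-yl]acrylate
Conditions: HF·pyridine, pyridine, THF, 0 °C → rt
Reagents that add atoms: none
Why: Fluoride-mediated desilylation under buffered, weakly acidic conditions breaks only the Si–O bond, so the base-sensitive bicyclic core, the tert-butyl ester and the C7 configuration should be unaffected.

Step 16
Reactants: 23 tert-butyl (E)-3-[(7R)-7-hydroxy-7-methyl-6,8-dioxo-7,8-dihydro-6H-isochromen-3-yl]acrylate; 22 2-methyl-4,6-bis(triethylsilyloxy)benzoyl chloride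
Product: 24 (7R)-3-[(E)-3-tert-butoxy-3-oxoprop-1-enyl]-7-methyl-6,8-dioxo-7,8-dihydro-6H-isochromen-7-yl 2-methyl-4,6-bis(triethylsilyloxy)benzoate
Conditions: 22 (1.5 equiv), Et3N, DMAP (0.5 equiv), CH2Cl2, 0 °C → rt
Reagents that add atoms: none
Why: DMAP-catalysed acylation (nucleophilic catalysis) of the tertiary alcohol, which is made acidic by its two flanking carbonyls, forms only the O–acyl bond, so C7 keeps its configuration.

Step 17
Reactants: 24 (7R)-3-[(E)-3-tert-butoxy-3-oxoprop-1-enyl]-7-methyl-6,8-dioxo-7,8-dihydro-6H-isochromen-7-yl 2-methyl-4,6-bis(triethylsilyloxy)benzoate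
Product: 25 mitorubrinic acid
Conditions: TFA/CH2Cl2 (1:2), H2O (5 equiv), 0 °C → rt
Reagents that add atoms: none
Why: Acidolysis in one pot: TFA cleaves the tert-butyl ester through the tert-butyl cation and hydrolyses the acid-labile aryl silyl ethers, while the C7 ester cannot ionise (its cation would sit between two carbonyls) and the bicyclic core tolerates acid.

Compound list
1 | (S)-lactic acid | C[C@H](O)C(=O)O | starting material
2 | pivalaldehyde | CC(C)(C)C=O | starting material
3 | (2S,5S)-2-tert-butyl-5-methyl-1,3-dioxolan-4-one (cis) | C[C@@H]1O[C@H](C(C)(C)C)OC1=O | intermediate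
4 | lithium (2S)-2-tert-butyl-5-methyl-1,3-dioxol-4-olate (enolate of 3, not isolated) | CC1=C(O[Li])O[C@@H](C(C)(C)C)O1 | intermediate
5 | (2S,5R)-2-tert-butyl-5-(1-hydroxyethyl)-5-methyl-1,3-dioxolan-4-one (carbinol epimers) | C[C@]1(C(C)O)O[C@H](C(C)(C)C)OC1=O | intermediate
6 | (2R)-2,3-dihydroxy-2-methylbutanoic acid (C3 epimers) | CC(O)[C@@](C)(O)C(=O)O | intermediate
7 | triethylsilyl (2R)-2-methyl-2,3-bis(triethylsilyloxy)butanoate | CC(O[Si](CC)(CC)CC)[C@@](C)(O[Si](CC)(CC)CC)C(=O)O[Si](CC)(CC)CC | intermediate
8 | (2R)-2-methyl-2,3-bis(triethylsilyloxy)butanoyl chloride | CC(O[Si](CC)(CC)CC)[C@@](C)(O[Si](CC)(CC)CC)C(Cl)=O | intermediate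
9 | kojic acid | OCc1cc(=O)c(O)co1 | starting material
10 | 6-(hydroxymethyl)-4-oxo-4H-pyran-3-yl trifluoromethanesulfonate | OCc1cc(=O)c(OS(=O)(=O)C(F)(F)F)co1 | intermediate
11 | 6-formyl-4-oxo-4H-pyran-3-yl trifluoromethanesulfonate (not isolated) | O=Cc1cc(=O)c(OS(=O)(=O)C(F)(F)F)co1 | intermediate
12 | tert-butyl (E)-3-[4-oxo-5-(trifluoromethylsulfonyloxy)-4H-pyran-2-yl]acrylate | CC(C)(C)OC(=O)/C=C/c1cc(=O)c(OS(=O)(=O)C(F)(F)F)co1 | intermediate
13 | tert-butyl (E)-3-[4-oxo-5-(trimethylstannyl)-4H-pyran-2-yl]acrylate | CC(C)(C)OC(=O)/C=C/c1cc(=O)c([Sn](C)(C)C)co1 | intermediate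
14 | tert-butyl (E)-3-{5-[(2R)-2-methyl-2,3-bis(triethylsilyloxy)butanoyl]-4-oxo-4H-pyran-2-yl}acrylate | CC(O[Si](CC)(CC)CC)[C@@](C)(O[Si](CC)(CC)CC)C(=O)c1coc(/C=C/C(=O)OC(C)(C)C)cc1=O | intermediate
15 | tert-butyl (E)-3-{5-[(2R)-3-hydroxy-2-methyl-2-(triethylsilyloxy)butanoyl]-4-oxo-4H-pyran-2-yl}acrylate (carbinol epimers) | CC(O)[C@@](C)(O[Si](CC)(CC)CC)C(=O)c1coc(/C=C/C(=O)OC(C)(C)C)cc1=O | intermediate
16 | tert-butyl (E)-3-{5-[(2R)-2-methyl-3-oxo-2-(triethylsilyloxy)butanoyl]-4-oxo-4H-pyran-2-yl}acrylate (key-step precursor) | CC(=O)[C@@](C)(O[Si](CC)(CC)CC)C(=O)c1coc(/C=C/C(=O)OC(C)(C)C)cc1=O | intermediate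
17 | tert-butyl (E)-3-{5-[(2R)-2-methyl-2-(triethylsilyloxy)-3-(trimethylsilyloxy)but-3-enoyl]-4-oxo-4H-pyran-2-yl}acrylate (not isolated) | C=C(O[Si](C)(C)C)[C@@](C)(O[Si](CC)(CC)CC)C(=O)c1coc(/C=C/C(=O)OC(C)(C)C)cc1=O | intermediate
18 | tert-butyl (E)-3-[(7R)-7-methyl-6,8-dioxo-7-(triethylsilyloxy)-4a-(trimethylsilyloxy)-4a,5,7,8-tetrahydro-6H-isochromen-3-yl]acrylate (either C4a epimer, not isolated) | CC[Si](CC)(CC)O[C@]1(C)C(=O)CC2(O[Si](C)(C)C)C=C(/C=C/C(=O)OC(C)(C)C)OC=C2C1=O | intermediate
19 | tert-butyl (E)-3-[(7R)-7-methyl-6,8-dioxo-7-(triethylsilyloxy)-7,8-dihydro-6H-isochromen-3-yl]acrylate (key-step product) | CC[Si](CC)(CC)O[C@]1(C)C(=O)C=C2C=C(/C=C/C(=O)OC(C)(C)C)OC=C2C1=O | intermediate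
20 | orsellinic acid | Cc1cc(O)cc(O)c1C(=O)O | starting material
21 | triethylsilyl 2-methyl-4,6-bis(triethylsilyloxy)benzoate | Cc1cc(O[Si](CC)(CC)CC)cc(O[Si](CC)(CC)CC)c1C(=O)O[Si](CC)(CC)CC | intermediate
22 | 2-methyl-4,6-bis(triethylsilyloxy)benzoyl chloride | Cc1cc(O[Si](CC)(CC)CC)cc(O[Si](CC)(CC)CC)c1C(Cl)=O | intermediate
23 | tert-butyl (E)-3-[(7R)-7-hydroxy-7-methyl-6,8-dioxo-7,8-dihydro-6H-isochromen-3-yl]acrylate | O[C@]1(C)C(=O)C=C2C=C(/C=C/C(=O)OC(C)(C)C)OC=C2C1=O | intermediate
24 | (7R)-3-[(E)-3-tert-butoxy-3-oxoprop-1-enyl]-7-methyl-6,8-dioxo-7,8-dihydro-6H-isochromen-7-yl 2-methyl-4,6-bis(triethylsilyloxy)benzoate | Cc1cc(O[Si](CC)(CC)CC)cc(O[Si](CC)(CC)CC)c1C(=O)O[C@]1(C)C(=O)C=C2C=C(/C=C/C(=O)OC(C)(C)C)OC=C2C1=O | intermediate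
25 | mitorubrinic acid, (7R) | Cc1cc(O)cc(O)c1C(=O)O[C@]1(C)C(=O)C=C2C=C(/C=C/C(=O)O)OC=C2C1=O | target

Total step count: 17.
Longest linear sequence: 12 steps (steps 1–5, 9–12, 15–17); steps 6–8 and 13–14 are side branches.

Steps most likely to fail

1. Step 12 (Proposed new method). What may go wrong: the enol silane may add at C1 instead of C4a and open ring B, the C4a adduct may fail to ionise, or the silyl triflate may strip the tert-butyl ester. Fallback (known chemistry, sets out from 16, returns at 19): the pyranone carbonyl oxygen of 16, by far its most nucleophilic oxygen, is methylated with MeOTf in CH2Cl2, the standard conversion of 4-pyranones into 4-alkoxypyrylium salts, to give the isolable 4-methoxypyrylium triflate F1. F1 is then exposed to a hindered, non-nucleophilic base (2,6-di-tert-butylpyridine in MeCN). The C–H acidic methyl ketone should condense at the methoxy-bearing carbon with loss of methanol, which is the established Knoevenagel-type reactivity of 4-alkoxypyrylium salts toward C–H acids, and this gives 19. Here the electrophile is a preformed salt with a true leaving group at C4a, and enolisation is a separate, base-controlled event.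

2. Step 9. What may go wrong: transmetalation from the electron-poor α-stannyl enone to the hindered acylpalladium intermediate may be slow, so that decarbonylation of the acyl complex or protodestannylation takes over. Fallback (sets out from 8 and 12, returns at 14, and also bypasses step 8): acid chloride 8 is reduced with LiAlH(OtBu)3 in THF at −78 °C to the aldehyde F2. F2 is coupled with enol triflate 12 in a Nozaki–Hiyama–Kishi reaction (CrCl2, catalytic NiCl2, DMF, rt), in which the alkenyl group is passed from nickel to chromium and adds to the aldehyde in preference to the ketone and ester groups, giving the C8 allylic alcohol F3 as an epimer mixture. Dess–Martin oxidation of F3 then gives ketone 14.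

3. Step 16. What may go wrong: the tetrahedral intermediate between a tertiary alcohol flanked by two carbonyls and a di-ortho-substituted acylpyridinium ion is congested, so acylation may stall while the aryl silyl ethers or the bicyclic core slowly degrade. Fallback (sets out from 22 and 23, returns at 24): 22 is treated with AgOTf in CH2Cl2 at −40 °C, which precipitates AgCl and gives the aroyl triflate F4. For a 2,6-disubstituted, donor-substituted arene this is in equilibrium with the linear acylium ion. That sterically undemanding electrophile should acylate 23 in the presence of 2,6-di-tert-butylpyridine (acylium-type esterification of hindered partners) to give 24.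

Further compounds
F1 | step 12 | 4-methoxypyrylium triflate derived from 16 by O-methylation of the pyranone carbonyl (C7 unchanged) | COc1cc(/C=C/C(=O)OC(C)(C)C)[o+]cc1C(=O)[C@](C)(O[Si](CC)(CC)CC)C(C)=O.[O-]S(=O)(=O)C(F)(F)F
F2 | step 9 | (2R)-2-methyl-2,3-bis(triethylsilyloxy)butanal | CC(O[Si](CC)(CC)CC)[C@@](C)(O[Si](CC)(CC)CC)C=O
F3 | step 9 | C8 secondary alcohol corresponding to ketone 14: tert-butyl (E)-3-{5-[1-hydroxy-2-methyl-2,3-bis(triethylsilyloxy)butyl]-4-oxo-4H-pyran-2-yl}acrylate (carbinol epimers, C7 geometry as in 14) | CC(O[Si](CC)(CC)CC)[C@@](C)(O[Si](CC)(CC)CC)C(O)c1coc(/C=C/C(=O)OC(C)(C)C)cc1=O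
F4 | step 16 | 2-methyl-4,6-bis(triethylsilyloxy)benzoyl trifluoromethanesulfonate | Cc1cc(O[Si](CC)(CC)CC)cc(O[Si](CC)(CC)CC)c1C(=O)OS(=O)(=O)C(F)(F)F
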